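Watch the last reading.

| flask | starting material | coupling partner | time |
|---|---|---|---|
| east | 0.200 M | 0.200 M |  |
| north | 0.200 M | 0.300 M |  |
| south-west | 0.600 M | 0.200 M |  |
| north-west | 0.200 M | 0.600 M | 24 min |

| run | time / min | [target] / M |
|---|---|---|
| east run | 0.96 | 0.0056 |
| east run | 1.8 | 0.0180 |
| east run | 3.5 | 0.0382 |
| east run | 6.6 | 0.0682 |
| east run | 13 | 0.0878 |
| east run | 24 | 0.0976 |
| north run | 0.96 | 0.0105 |
| north run | 1.8 | 0.0242 |
| north run | 3.5 | 0.0555 |
| north run | 6.6 | 0.0838 |
| north run | 13 | 0.1013 |
| north run | 24 | 0.1081 |
| south-west run | 0.96 | 0.0126 |
| south-west run | 1.8 | 0.0335 |
| south-west run | 3.5 | 0.0810 |
| south-west run | 6.6 | 0.1292 |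
| south-west run | 13 | 0.1662 |
| south-west run | 24 | 0.1819 |

(readings scatter by 0.001 M)

- how the opening rate goes with [starting material] round the charge of the east run: the exponent of the rate at two percent of starting material gone to target (one fixed amount of target, the same in the runs compared)
- how the opening rate goes with [coupling partner] round the charge of the east run: the exponent of the rate at two percent of starting material gone to target
- target in the north-west run at 24 min, as a share of the starting material charged

- Overall: starting material + coupling partner -> target.
- Constant volume, constant temperature.
- Bound and free are read together.
- "The second partner" is coupling partner.
- An order is taken over about fifteen percent of the charge, up and down.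

You asked for a quick number on the north-west run, so I reckon from the last readings of the two runs with its charge of starting material. Starting material is the limiting reagent in the north-west run. I call the loss ratio the starting material not found as target per target made at 24 min. The east run gives 1.05 at 0.200 M of coupling partner, and the north run gives 0.850 at 0.300 M.

I write the ratio as a base plus a correction that goes as one over the charge of coupling partner. The size of that correction is the partner term, from the two ratios:

partner term = 0.119 M

base = 0.452

north-west ratio = 0.452 + 0.199 = 0.651

share = 60.6 %

In the north-west run the correction is the smaller part, and I commit to that share.

The forecast you sent has orders of 0.4 in starting material and 0.5 in coupling partner, and a share of 60 %. It begins from “The target stalls well short of the charge” and extrapolates the plateau in coupling partner. I take its orders as they stand, and my share lies 0.60 percentage points above its share.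

Round the charge of the east run, the opening rate has orders of 0.45 in starting material and 0.55 in coupling partner. The north-west run gives a share of 56.7 % at 24 min, so the forecast stands within its margins.

    starting material ⇌ intermediate + by-product (0.7440 min⁻¹, 0.7320 M⁻¹ min⁻¹)
    intermediate + coupling partner → target (1.140 M⁻¹ min⁻¹)
    starting material → decomposed substrate (0.5142 min⁻¹)
    2 starting material ⇌ idle substrate dimer, settled at all times (5.710 M⁻¹)

In the north-west run, while starting material is present, it goes to intermediate and by-product and also to decomposed substrate, with the constants in the ratio 0.691, and intermediate meets coupling partner to give target. The simulated share means a loss ratio of 0.765 against my 0.651; its excess over that constant ratio is 0.0740, where my partner term put 0.199. In the south-west run the rule gives a ratio of 1.05, or 0.293 M of target, which is more than the 0.200 M of coupling partner charged, and the reading at 24 min is 0.1819 M.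

The readings were generated by integration for substances that don't exist; noise was put on by code.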